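Atom labels: oxolane O1, C2 (bears the catechol ring), C3 (bears C9H2OH), C4 (bears carbinol C7 and, through it, the guaiacyl ring), C5 (CH2).
Feature: C4 lies next to C7 and C2 lies β to C9. With C7 drawn as a 1-arylvinyl carbon, C4 is an allylic terminus. With a second carboxyl on C3, the C2–C3 pair is an arylidene malonate. The ring therefore divides into O1–C5–C4 (a vinyl epoxide) and C2–C3.
Endgame disconnections: the benzyl ethers; the C7/C9 diol from a cis-fused γ-lactone C7–O–C9(=O); C3–H from loss of the spare ester; C7–H from an aryl ketone; the ketone oxygen from the C7=CH2 group.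
Key disconnection: O1–C2 and C3–C4 together, in a palladium-catalysed (3+2) cycloaddition that carries both enantiomers of the racemic epoxide into one oxolane.
Ring order: the oxolane first (step 6); a temporary lactone ring second (step 8), which tells the two esters apart and fixes C3, and is opened again in step 10.

Key step: step 6

Assumption: the (R,R)-bisphosphine is written for the (2R,4R)-cycloadduct; the sense of induction for an allyl unit with an aryl group on its central carbon cannot be read from the parent system, and the (S,S)-ligand takes its place if the first experiment shows the opposite sense.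

Step 1
Reactants: 1 3,4-bis(benzyloxy)benzaldehyde; 2 dimethyl malonate
Product: 3 dimethyl 2-[3,4-bis(benzyloxy)benzylidene]malonate
Conditions: piperidine (10 mol %), AcOH (10 mol %), toluene, reflux, Dean–Stark trap
Reagents that add atoms: none
Why: Knoevenagel condensation of a non-enolisable aromatic aldehyde with a malonate, driven to completion by azeotropic removal of water; no stereocentre is formed.

Step 2
Reactants: 4 4-(benzyloxy)-3-methoxybenzaldehyde (O-benzylvanillin)
Product: 5 1-(benzyloxy)-2-methoxy-4-(2-methoxyethenyl)benzene (E/Z mixture)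
Conditions: Ph3P(CH2OMe)Cl, KOtBu, THF, 0 °C to rt
Reagents that add atoms: (methoxymethyl)triphenylphosphonium chloride, COC[P+](c1ccccc1)(c1ccccc1)c1ccccc1.[Cl-]
Why: Wittig methoxymethylenation of an aromatic aldehyde is a standard one-carbon homologation, and the alkene geometry does not matter because both isomers hydrolyse to the same aldehyde.

Step 3
Reactants: 5 1-(benzyloxy)-2-methoxy-4-(2-methoxyethenyl)benzene
Product: 6 2-[4-(benzyloxy)-3-methoxyphenyl]acetaldehyde
Conditions: 2 M aq. HCl, THF, 50 °C
Reagents that add atoms: water, O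
Why: Acid-catalysed enol ether hydrolysis (protonation at the β carbon, addition of water, loss of methanol) frees the arylacetaldehyde under conditions that leave aryl benzyl and methyl ethers intact.

Step 4
Reactants: 6 2-[4-(benzyloxy)-3-methoxyphenyl]acetaldehyde
Product: 7 2-[4-(benzyloxy)-3-methoxyphenyl]prop-2-enal
Conditions: 37% aq. CH2O, pyrrolidine (10 mol %), EtCO2H (10 mol %), i-PrOH, 45 °C
Reagents that add atoms: formaldehyde, C=O
Why: Organocatalytic α-methylenation (Mannich condensation, then elimination of the amine) acts at the only enolisable position of 6, and the sensitive 2-arylacrolein is carried on without storage.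

Step 5
Reactants: 7 2-[4-(benzyloxy)-3-methoxyphenyl]prop-2-enal; 8 trimethylsulfonium iodide
Product: 9 rac-2-{1-[4-(benzyloxy)-3-methoxyphenyl]ethenyl}oxirane
Conditions: 8, KOtBu, DMSO–THF, 0 °C, then 7; Et3N-deactivated silica
Reagents that add atoms: trimethylsulfonium iodide (compound 8), C[S+](C)C.[I-]
Why: Corey–Chaykovsky epoxidation, in which the unstabilised sulfonium ylide adds irreversibly to the carbonyl carbon of the enal and the betaine closes with loss of dimethyl sulfide, should give the vinyl epoxide as the racemate, which is all the dynamic key step requires.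

Step 6
Reactants: 3 dimethyl 2-[3,4-bis(benzyloxy)benzylidene]malonate; 9 rac-2-{1-[4-(benzyloxy)-3-methoxyphenyl]ethenyl}oxirane
Product: 10 dimethyl (2R,4R)-2-[3,4-bis(benzyloxy)phenyl]-4-{1-[4-(benzyloxy)-3-methoxyphenyl]ethenyl}oxolane-3,3-dicarboxylate (2,4-trans)
Conditions: Pd2(dba)3·CHCl3 (2.5 mol %), (1R,2R)-N,N'-bis[2-(diphenylphosphino)benzoyl]cyclohexane-1,2-diamine (7.5 mol %), toluene, rt, slow addition of 9
Reagents that add atoms: none
Why: Zerovalent palladium ionises the allylic C4–O bond of either enantiomer of 9 to a zwitterion, a palladium-bound 2-aryl-η3-allyl unit (C4–C7–CH2) carrying the C5 alkoxide, and the two diastereomeric complexes exchange allyl faces through the η1 form bound at the unsubstituted CH2 terminus faster than they are consumed, so that both epoxide enantiomers drain through one complex (dynamic kinetic asymmetric transformation). The alkoxide adds reversibly to the β carbon of 3 (oxa-Michael addition, O1–C2), and the resulting malonate carbanion alkylates the allyl unit at C4 on the face remote from palladium (C3–C4), releasing the catalyst. The closest known reaction type is the palladium-catalysed (3+2) cycloaddition of vinyl epoxides with doubly activated alkenes, combined with the deracemising allylic substitution of butadiene monoepoxide with this ligand class; the aryl group on the central allyl carbon extends the known substrate range. The oxolane closes in a 5-exo mode at the internal allyl terminus with the arylvinyl group left outside the ring, whereas attack at the CH2 terminus would need a seven-membered ring, so the length of the O1–C2–C3 tether secures the regiochemistry. C4 is set by the ligand, which decides which allyl face is alkylated, and C2 is set in the same ring closure, because the reversible oxa-Michael step supplies both C2 epimers of the open adduct and only the faster-closing one is drained (Curtin–Hammett situation), the wanted one holding the catechol ring and the emerging arylvinyl group on opposite ring faces. The step needs enantioface selectivity, the 2,4-trans relation and capture of the alkoxide before the zwitterion isomerises by hydride shift; the gem-diester helps by keeping C3 non-stereogenic so that only two centres must be controlled, slow addition of 9 keeps the acceptor in excess over the zwitterion, and the trans preference itself has to be won by the choice of ligand.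

Step 7
Reactants: 10 dimethyl (2R,4R)-2-[3,4-bis(benzyloxy)phenyl]-4-{1-[4-(benzyloxy)-3-methoxyphenyl]ethenyl}oxolane-3,3-dicarboxylate
Product: 12 dimethyl (2R,4R)-4-[4-(benzyloxy)-3-methoxybenzoyl]-2-[3,4-bis(benzyloxy)phenyl]oxolane-3,3-dicarboxylate, via vicinal diol 11 (not isolated)
Conditions: OsO4 (2 mol %), NaIO4 (4 equiv), 2,6-lutidine (2 equiv), 1,4-dioxane–H2O (3:1), rt
Reagents that add atoms: OsO4 (osmium tetroxide, oxygen carrier), O=[Os](=O)(=O)=O; NaIO4 (sodium metaperiodate, terminal oxidant), [Na+].[O-]I(=O)(=O)=O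
Why: Lemieux–Johnson cleavage (dihydroxylation of the only alkene, then glycol fission) removes the CH2 terminus as formaldehyde without attacking the protected electron-rich arenes, and the lutidine buffer keeps the medium near neutral so that the ketone neither epimerises at C4 nor loses O1 from C5 by β-elimination.

Step 8
Reactants: 12 dimethyl (2R,4R)-4-[4-(benzyloxy)-3-methoxybenzoyl]-2-[3,4-bis(benzyloxy)phenyl]oxolane-3,3-dicarboxylate
Product: 14 methyl (3R,3aR,6R,6aS)-6-[3,4-bis(benzyloxy)phenyl]-3-[4-(benzyloxy)-3-methoxyphenyl]-1-oxotetrahydro-1H,3H-furo[3,4-c]furan-6a-carboxylate, via hydroxy diester 13 (not isolated)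
Conditions: 2-methyl-CBS-oxazaborolidine (30 mol %, the enantiomer that delivers 7R), BH3·SMe2 (1 equiv), THF, −20 °C; MeOH; then DBU (20 mol %), toluene, 40 °C
Reagents that add atoms: none
Why: Corey–Bakshi–Shibata reduction, in which the oxazaborolidine binds the ketone oxygen at the lone pair remote from the aryl ring and passes hydride from the coordinated borane to one carbonyl face, should set C7 as R with the chosen catalyst enantiomer, by reagent control against the Felkin–Anh bias of C4, and the carbinol can then acylate only at the C3 ester on its own ring face (base-catalysed transesterification to a γ-lactone), which tells the two esters apart and places the guaiacyl ring on the concave face of the cis-fused bicycle.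

Step 9
Reactants: 14 methyl (3R,3aR,6R,6aS)-6-[3,4-bis(benzyloxy)phenyl]-3-[4-(benzyloxy)-3-methoxyphenyl]-1-oxotetrahydro-1H,3H-furo[3,4-c]furan-6a-carboxylate
Product: 15 (3R,3aR,6S,6aS)-6-[3,4-bis(benzyloxy)phenyl]-3-[4-(benzyloxy)-3-methoxyphenyl]tetrahydro-1H,3H-furo[3,4-c]furan-1-one
Conditions: LiCl (3 equiv), H2O (3 equiv), DMSO, 130 °C
Reagents that add atoms: none
Why: Krapcho dealkoxycarbonylation, in which chloride takes the methyl group by SN2, the carboxylate loses CO2 and the lactone enolate can be protonated only to the cis-fused bicyclo[3.3.0] skeleton, should place H3 cis to H4 and C9 trans to the catechol ring, while ring opening by loss of O1 from C2 is held back because the C2–O1 bond lies near the nodal plane of the enolate (the reverse of a 5-endo closure).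

Step 10
Reactants: 15 (3R,3aR,6S,6aS)-6-[3,4-bis(benzyloxy)phenyl]-3-[4-(benzyloxy)-3-methoxyphenyl]tetrahydro-1H,3H-furo[3,4-c]furan-1-one
Product: 16 {(2S,3R,4R)-4-{(R)-[4-(benzyloxy)-3-methoxyphenyl](hydroxy)methyl}-2-[3,4-bis(benzyloxy)phenyl]oxolan-3-yl}methanol
Conditions: LiAlH4, THF, 0 °C; aq. potassium sodium tartrate
Reagents that add atoms: none
Why: Lactone reduction with LiAlH4 breaks only the acyl C9–O bond, so C7 keeps its oxygen and its configuration and C9 becomes the hydroxymethyl group, and the non-acidic work-up avoids ionisation at C7 and closure to a furofuran.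

Step 11
Reactants: 16 {(2S,3R,4R)-4-{(R)-[4-(benzyloxy)-3-methoxyphenyl](hydroxy)methyl}-2-[3,4-bis(benzyloxy)phenyl]oxolan-3-yl}methanol
Product: 17 4-[(2S,3R,4R)-4-[(R)-hydroxy(4-hydroxy-3-methoxyphenyl)methyl]-3-(hydroxymethyl)oxolan-2-yl]benzene-1,2-diol
Conditions: H2 (1 atm), 10% Pd/C, EtOAc–EtOH, rt, stopped after uptake of three equivalents
Reagents that add atoms: none
Why: Catalytic hydrogenolysis cleaves the three aryl benzyl ethers much faster than the secondary benzylic C7–OH and C2–O1 bonds under neutral conditions at one atmosphere, and no stereocentre is touched.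

Compound list
1 | 3,4-bis(benzyloxy)benzaldehyde | O=Cc1ccc(OCc2ccccc2)c(OCc2ccccc2)c1 | starting material
2 | dimethyl malonate | COC(=O)CC(=O)OC | starting material
3 | dimethyl 2-[3,4-bis(benzyloxy)benzylidene]malonate | COC(=O)C(=Cc1ccc(OCc2ccccc2)c(OCc3ccccc3)c1)C(=O)OC | intermediate
4 | 4-(benzyloxy)-3-methoxybenzaldehyde | COc1cc(C=O)ccc1OCc1ccccc1 | starting material
5 | 1-(benzyloxy)-2-methoxy-4-(2-methoxyethenyl)benzene (E/Z mixture) | COC=Cc1ccc(OCc2ccccc2)c(OC)c1 | intermediate
6 | 2-[4-(benzyloxy)-3-methoxyphenyl]acetaldehyde | O=CCc1ccc(OCc2ccccc2)c(OC)c1 | intermediate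
7 | 2-[4-(benzyloxy)-3-methoxyphenyl]prop-2-enal | C=C(C=O)c1ccc(OCc2ccccc2)c(OC)c1 | intermediate
8 | trimethylsulfonium iodide | C[S+](C)C.[I-] | starting material
9 | rac-2-{1-[4-(benzyloxy)-3-methoxyphenyl]ethenyl}oxirane | COc1cc(C(=C)C2CO2)ccc1OCc3ccccc3 | intermediate
10 | dimethyl (2R,4R)-2-[3,4-bis(benzyloxy)phenyl]-4-{1-[4-(benzyloxy)-3-methoxyphenyl]ethenyl}oxolane-3,3-dicarboxylate | COc1cc(C(=C)[C@H]2CO[C@H](c3ccc(OCc4ccccc4)c(OCc5ccccc5)c3)C2(C(=O)OC)C(=O)OC)ccc1OCc6ccccc6 | intermediate
11 | dimethyl (2R,4R)-2-[3,4-bis(benzyloxy)phenyl]-4-{1-[4-(benzyloxy)-3-methoxyphenyl]-1,2-dihydroxyethyl}oxolane-3,3-dicarboxylate (C7 epimers) | COc1cc(C(O)(CO)[C@H]2CO[C@H](c3ccc(OCc4ccccc4)c(OCc5ccccc5)c3)C2(C(=O)OC)C(=O)OC)ccc1OCc6ccccc6 | intermediate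
12 | dimethyl (2R,4R)-4-[4-(benzyloxy)-3-methoxybenzoyl]-2-[3,4-bis(benzyloxy)phenyl]oxolane-3,3-dicarboxylate | COc1cc(C(=O)[C@H]2CO[C@H](c3ccc(OCc4ccccc4)c(OCc5ccccc5)c3)C2(C(=O)OC)C(=O)OC)ccc1OCc6ccccc6 | intermediate
13 | dimethyl (2R,4R)-4-{(R)-[4-(benzyloxy)-3-methoxyphenyl](hydroxy)methyl}-2-[3,4-bis(benzyloxy)phenyl]oxolane-3,3-dicarboxylate | COc1cc([C@H](O)[C@H]2CO[C@H](c3ccc(OCc4ccccc4)c(OCc5ccccc5)c3)C2(C(=O)OC)C(=O)OC)ccc1OCc6ccccc6 | intermediate
14 | methyl (3R,3aR,6R,6aS)-6-[3,4-bis(benzyloxy)phenyl]-3-[4-(benzyloxy)-3-methoxyphenyl]-1-oxotetrahydro-1H,3H-furo[3,4-c]furan-6a-carboxylate (cis-fused; guaiacyl ring endo, catechol ring exo) | COc1cc([C@@H]2OC(=O)[C@@]3(C(=O)OC)[C@@H]2CO[C@@H]3c4ccc(OCc5ccccc5)c(OCc6ccccc6)c4)ccc1OCc7ccccc7 | intermediate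
15 | (3R,3aR,6S,6aS)-6-[3,4-bis(benzyloxy)phenyl]-3-[4-(benzyloxy)-3-methoxyphenyl]tetrahydro-1H,3H-furo[3,4-c]furan-1-one | COc1cc([C@@H]2OC(=O)[C@H]3[C@@H]2CO[C@@H]3c4ccc(OCc5ccccc5)c(OCc6ccccc6)c4)ccc1OCc7ccccc7 | intermediate
16 | {(2S,3R,4R)-4-{(R)-[4-(benzyloxy)-3-methoxyphenyl](hydroxy)methyl}-2-[3,4-bis(benzyloxy)phenyl]oxolan-3-yl}methanol | COc1cc([C@H](O)[C@H]2CO[C@H](c3ccc(OCc4ccccc4)c(OCc5ccccc5)c3)[C@H]2CO)ccc1OCc6ccccc6 | intermediate
17 | 4-[(2S,3R,4R)-4-[(R)-hydroxy(4-hydroxy-3-methoxyphenyl)methyl]-3-(hydroxymethyl)oxolan-2-yl]benzene-1,2-diol | COc1cc([C@H](O)[C@H]2CO[C@H](c3ccc(O)c(O)c3)[C@H]2CO)ccc1O | target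

Total step count: 11. Longest linear sequence: 10 steps (4 to 17, steps 2 to 11).

Steps most likely to fail

Step 6.
- What may go wrong: the allyl complexes may be trapped before they have exchanged faces. The ring closure may discriminate poorly between the two C2 epimers of the open adduct. The electron-rich acceptor may hold the alkoxide too weakly, so that enantioface and 2,4-trans selectivity are low.
- Fallback: absolute control is moved from the ligand to a later reagent. It sets out from 3 and 9 and comes back at 12. With Pd(PPh3)4 in THF the same cycloaddition makes no demand on a chiral ligand. After chromatography to secure the 2,4-trans relation, it should give the racemate, that is 10 together with its enantiomer, dimethyl (2S,4S)-2-[3,4-bis(benzyloxy)phenyl]-4-{1-[4-(benzyloxy)-3-methoxyphenyl]ethenyl}oxolane-3,3-dicarboxylate F1. Lemieux–Johnson cleavage as in step 7 turns the pair into 12 and the enantiomeric (2S,4S)-ketone F2. A kinetic resolution by Corey–Bakshi–Shibata reduction follows, with the oxazaborolidine enantiomer that gives the 7R carbinol and about half an equivalent of hydride. In F2 the catalyst and the Felkin–Anh preference address the same carbonyl face, so F2 should be consumed first and leave as the exo-aryl lactone ester F3. Compound 12, in which the two influences oppose each other, is recovered by chromatography and enters step 8.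

Step 8.
- What may go wrong: hydride delivery may follow the substrate rather than the catalyst. C4 carries the quaternary C3, and attack anti to it (Felkin–Anh) leads to the 7S carbinol, so the catalyst works in a mismatched pairing and facial selectivity may be poor. Closure of the lactone with the aryl ring on the concave face may also be slow.
- Fallback: the roles of nucleophile and resident group at C7 are exchanged, so that the same substrate bias now gives 7R. It sets out from 3 and comes back at 14. Commercial racemic 2-vinyloxirane and 3 under the conditions of step 6 should give dimethyl (2R,4R)-2-[3,4-bis(benzyloxy)phenyl]-4-ethenyloxolane-3,3-dicarboxylate F4. Lemieux–Johnson cleavage gives dimethyl (2R,4R)-2-[3,4-bis(benzyloxy)phenyl]-4-formyloxolane-3,3-dicarboxylate F5. [4-(Benzyloxy)-3-methoxyphenyl]magnesium bromide F6, made from 1-(benzyloxy)-4-bromo-2-methoxybenzene and magnesium, is added in THF at −78 °C, where an aldehyde reacts far faster than the esters. The aryl group arrives anti to C3, and a chelate through O1 exposes the same face. The magnesium alkoxide of 13 that results should close to 14 on warming.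

Step 9.
- What may go wrong: at the Krapcho temperature the electron-rich benzylic C7–O(acyl) bond may ionise, or be attacked by chloride, and reclose. The guaiacyl ring would then drift from the concave to the more stable convex face, which means loss of configuration at C7.
- Fallback: alkyl–oxygen cleavage at high temperature is replaced by acyl–oxygen hydrolysis and a separate, milder decarboxylation. It sets out from 14 and comes back at 15. Me3SnOH in 1,2-dichloroethane at 60 °C should hydrolyse the methyl ester to (3R,3aR,6R,6aS)-6-[3,4-bis(benzyloxy)phenyl]-3-[4-(benzyloxy)-3-methoxyphenyl]-1-oxotetrahydro-1H,3H-furo[3,4-c]furan-6a-carboxylic acid F7. As a malonic half-acid, F7 should lose CO2 in refluxing MeCN with catalytic Cu2O. Protonation of the enol is again possible only to the cis-fused bicycle 15.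

Further compounds
F1 | step 6 | dimethyl (2S,4S)-2-[3,4-bis(benzyloxy)phenyl]-4-{1-[4-(benzyloxy)-3-methoxyphenyl]ethenyl}oxolane-3,3-dicarboxylate (enantiomer of 10) | COc1cc(C(=C)[C@@H]2CO[C@@H](c3ccc(OCc4ccccc4)c(OCc5ccccc5)c3)C2(C(=O)OC)C(=O)OC)ccc1OCc6ccccc6
F2 | step 6 | dimethyl (2S,4S)-4-[4-(benzyloxy)-3-methoxybenzoyl]-2-[3,4-bis(benzyloxy)phenyl]oxolane-3,3-dicarboxylate (enantiomer of 12) | COc1cc(C(=O)[C@@H]2CO[C@@H](c3ccc(OCc4ccccc4)c(OCc5ccccc5)c3)C2(C(=O)OC)C(=O)OC)ccc1OCc6ccccc6
F3 | step 6 | methyl (3R,3aS,6S,6aR)-6-[3,4-bis(benzyloxy)phenyl]-3-[4-(benzyloxy)-3-methoxyphenyl]-1-oxotetrahydro-1H,3H-furo[3,4-c]furan-6a-carboxylate (both aryl rings exo) | COc1cc([C@@H]2OC(=O)[C@]3(C(=O)OC)[C@H]2CO[C@H]3c4ccc(OCc5ccccc5)c(OCc6ccccc6)c4)ccc1OCc7ccccc7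
F4 | step 8 | dimethyl (2R,4R)-2-[3,4-bis(benzyloxy)phenyl]-4-ethenyloxolane-3,3-dicarboxylate | C=C[C@H]1CO[C@H](c2ccc(OCc3ccccc3)c(OCc4ccccc4)c2)C1(C(=O)OC)C(=O)OC
F5 | step 8 | dimethyl (2R,4R)-2-[3,4-bis(benzyloxy)phenyl]-4-formyloxolane-3,3-dicarboxylate | O=C[C@H]1CO[C@H](c2ccc(OCc3ccccc3)c(OCc4ccccc4)c2)C1(C(=O)OC)C(=O)OC
F6 | step 8 | [4-(benzyloxy)-3-methoxyphenyl]magnesium bromide | COc1cc([Mg]Br)ccc1OCc1ccccc1
F7 | step 9 | (3R,3aR,6R,6aS)-6-[3,4-bis(benzyloxy)phenyl]-3-[4-(benzyloxy)-3-methoxyphenyl]-1-oxotetrahydro-1H,3H-furo[3,4-c]furan-6a-carboxylic acid | COc1cc([C@@H]2OC(=O)[C@@]3(C(=O)O)[C@@H]2CO[C@@H]3c4ccc(OCc5ccccc5)c(OCc6ccccc6)c4)ccc1OCc7ccccc7
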